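## Analysis of the target

The target 26 is a germacranolide of the furanoheliangolide type. With germacrane numbering, its ten-membered carbocycle C1–C10 is bridged by an ether oxygen between C3 and C10, so that C1 (ketone), C2=C3, C10 and this oxygen form a 3(2H)-furanone (ring A). An α-methylene-γ-butyrolactone O–C6–C7–C11(=C13)–C12 (ring B) is fused at C6/C7. C4=C5 is Z and carries methyl C15, C10 is quaternary and carries methyl C14, C8 bears the methacrylate and C9 a free hydroxyl. The five stereocentres are contiguous (6S,7S,8S,9R,10R): H6 and H7 are cis on ring B, C11 is anti to the C8 oxygen across C7–C8, the C8 and C9 oxygens have the threo relation of L-tartaric acid, and the C10 oxygen is anti to the C9 oxygen along the chain. Sensitive groups are three Michael acceptors (methylene lactone, methacrylate, the dienone of ring A with C4=C5), a Z alkene that can relax to E once conjugated to a carbonyl, and a C8 ester lying between a free hydroxyl and the lactone (acyl shift, translactonisation). The difficulty is the medium ring: it holds a flat five-membered ring and two further sp2 carbons, a closure at C6–C7 makes a ring that is only nine-membered when counted through the ether oxygen, and the lactone must come out cis-fused with the right sense towards C8. The strategy rests on ring B: its five atoms are those of an aldehyde (C6 and its oxygen), of the internal double bond of a terminal allene (C7=C11, C13 as the remaining CH2) and of one carbon monoxide (C12), so one (2+2+1) cyclocarbonylation can make ring B and close the carbocycle together.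

## Retrosynthetic reasoning

**26 back to 23.** The last operations change oxygen substituents only. 26 is traced to its C9 p-methoxybenzyl ether 25, 25 to the C8 alcohol 24, and 24 to the C8 silyl ether 23. The ester goes on after the ring system stands because it would not survive the organometallic steps. The two neighbouring oxygens carry orthogonal groups so that only O8 is acylated, and the benzyl-type ether is removed last because its oxidative cleavage is neutral.

**23 to 21 and 22.** Three bonds of ring B are cut at once: C6–C7, C11–C12 and C12–O6. This leaves the (Z)-enal 21, with a terminal allene on C8, and carbon monoxide 22. No other cut removes ring B and the medium ring together, creates C6 and C7 in one event, and leaves C8, C9 and C10 in an open chain where they can be set reliably. The forward reaction must bring the aldehyde and the internal allene bond onto one metal across a seven-atom tether and take up one molecule of 22.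

**21 to 19.** The aldehyde is the most fragile group and is made last: 21 comes from allylic alcohol 20, and 20 from its silyl ether 19. Only the oxidation level of C6 changes.

**19 to 17.** Ring A is opened at O–C3 and the C1 carbonyl is returned to a triple bond: the furanone is the hydrated, cyclised isomer of the γ-hydroxy ynone 17 (C10–OH, C1≡C2, C3=O). Forward, a secondary amine adds to C1 (enaminone 18) and acid closes O10 onto C3 and frees the C1 ketone. This ynone is chosen because it divides into two fragments of similar size at C2–C3.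

**17 to 16 and 3.** Cutting C2–C3 gives terminal alkyne 16 and the (Z)-N-methoxy-N-methylamide 3; the amide stops the acetylide addition at the ketone.

**3 to 1.** The Z geometry of C4=C5 is taken from a ring: in butenolide 1 the carbonyl and the CH2O group are held cis, and aminolysis (through 2) with silylation carries this into 3.

**16 to 13.** Two bonds at C10 are cut: C10–C14 and C10–C1. 16 comes from silylated carbinol 15, 15 from ynone 14 by addition of a methyl nucleophile, and 14 from amide 13 and a silyl-capped acetylide. The methyl group is added last because the C9 ether then chelates with the ketone and steers the reagent to the face of H9; the reverse order would need a non-chelated addition for the same result.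

**13 to 10.** The allene is returned to terminal alkyne 11 and a one-carbon unit (C13), through propargylic amine 12; 11 comes from aldehyde 10 by one-carbon homologation (C11). The allene is made before the second alkyne (C1≡C2) appears, so only one terminal alkyne is ever present.

**10 to 4.** 10 is the oxidised form of hydroxy amide 9, the ring-opened form of lactone 8, which comes from hydroxy lactone 7. 7 keeps the four carbons and both stereocentres of diethyl L-tartrate 4: mono-etherification of the C2-symmetric diol (5) makes the esters different, a hydroxyl-directed reduction removes the ester next to the free hydroxyl (6), and lactonisation stores the two different ends. C8 and C9 are bought, not made.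

## Alternatives that were turned down

**Alternative 1:** ring expansion by Eschenmoser–Tanabe fragmentation.
- Disconnection: the carbocycle is not closed but released from a bicyclo[4.4.0] precursor, reached from guaiacol A2 by dearomatisation, by breaking the shared C1–C6 bond.
- Forward key step: the tosylhydrazone of a ring-fusion epoxy ketone loses nitrogen and sulfinate and opens to the ten-membered (Z)-enone ynone ketal A1; C1≡C2 and the C6 ketone appear together.
- For it: there is no macrocyclisation entropy, the ring size is fixed by the precursor, the Z alkene is inherited from a six-membered ring, and the fragmentation type is well established for cyclodecynones. On these points it is stronger than the chosen route, whose ring closure is unproven and whose enal can isomerise.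
- Against it: A1 has neither ring A nor ring B. C6 must be reduced from the face that leads to the cis lactone in a flexible enone, the ester arm lactonised and methylenated at C11, ketal and acetonide opened, the γ-hydroxy ynone cyclised across the ring, and the C8/C9 groups exchanged, about ten operations. Before the fragmentation, C7, C8, C9 and the quaternary C10 must be set on the bicycle from an achiral arene. A ten-membered ring holding a triple bond, a Z enone and a ketal carbon is strained, so the fragmentation may stall.
- Comparison: the chosen route reaches 23, with both rings and all five stereocentres, in 15 steps and needs three more. It accepts a riskier ring formation in exchange for C6, C7 and the lactone arriving at the final oxidation level in one step.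

**Alternative 2:** [2,3]-Wittig ring contraction.
- Disconnection: C7–C8, inside a 13-membered allyl ether ring in which O8 is bonded to C13.
- Forward key step: the enolate of the C9 ketone (carbanion at C8) rearranges, forming C7–C8 and breaking O–C13, to give the ten-membered ketone A3 with the C8 hydroxyl and the C11=C13 methylene.
- For it: contracting a large ring is easier than closing a nine- or ten-membered one, the reaction type is known for medium carbocycles, and A3 has the C8 hydroxyl free beside a ketone, so the methacrylate could go on without protecting-group exchange. On precedent and on C8/C9 differentiation it is stronger than the chosen route.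
- Against it: a strong base must form the C8 enolate in the presence of ring A, whose C15 methyl is vinylogously acidic. C7 and C8 are set by a transition state whose shape depends on the conformation of a 13-membered ring and on enolate geometry. C9 must then be reduced to the R alcohol, and C12 raised from a silyloxymethyl group to the acid and lactonised onto O6, five or six steps. The ether macrocycle needs the whole skeleton before the key step.
- Comparison: the chosen strategy takes C8 and C9 from 4 and sets C10 by chelation before any ring exists, and makes the lactone carbonyl from 22 instead of by three oxidation-level changes. It pays with a key step of less precedent.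

**Alternative 3:** carbene-catalysed crossed benzoin.
- Disconnection: C1–C10.
- Forward key step: a triazolium-derived carbene with an amidine base turns a C1 aldehyde into an acyl-anion equivalent that adds to the C10 methyl ketone, giving the tertiary alcohol, the C1 ketone and the ten-membered ketol A4, with C3 masked as a dithiane.
- For it: it is metal-free and runs near room temperature, C1 and C10 arrive at their final oxidation level, ring A follows by unmasking C3 and dehydrative closure, and no Z enal is needed because C4=C5 is not conjugated to a carbonyl until late. On mildness and on Z-alkene stability it is stronger than the chosen route.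
- Against it: aldehyde–ketone benzoin closures are established for five- and six-membered rings only, so the step is no better precedented at this ring size than the chosen one. The configuration of C10 would be decided by the facial choice of a methyl ketone in a flexible macrocyclic transition state. The C1 aldehyde has an enolisable C2 methylene and the addition is reversible. The open chain must already hold C6–C9, with the C6/C7 pair made by an acyclic allylation that gives the needed relation only with difficulty. Ring B is still to be built from the C12 silyloxymethyl group.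
- Comparison: both strategies stake everything on one new ring closure. The chosen one makes two rings, three skeletal bonds and two stereocentres in that step and needs three steps afterwards, where A4 needs about seven.

Key step: step 15

Assumption: 1, 4 and all reagents are purchasable; the C8 oxygen is carried as the silyl ether and the C9 oxygen as the p-methoxybenzyl ether (not the reverse), because the C9 ether has to chelate magnesium in step 10.

## Route

Step 1
Reactants: 1 3-methylfuran-2(5H)-one
Product: 3 (2Z)-4-[(tert-butyldimethylsilyl)oxy]-N-methoxy-N,2-dimethylbut-2-enamide, via hydroxy amide 2 (not isolated)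
Conditions: MeNH(OMe)·HCl, Me3Al, CH2Cl2, 0 °C to rt; aqueous potassium sodium tartrate; crude 2, TBSCl, imidazole, DMF, 0 °C
Reagents that add atoms: N,O-dimethylhydroxylamine hydrochloride, Cl.CNOC; tert-butyldimethylsilyl chloride, CC(C)(C)[Si](C)(C)Cl
Why: Weinreb aminolysis of a lactone by the dimethylaluminium amide opens 1 at the acyl–oxygen bond; carbonyl and CH2O were cis in the ring, so 2 and 3 are Z without any olefination, and immediate silylation should stop 2 from closing back to 1.

Step 2
Reactants: 4 diethyl L-tartrate [diethyl (2R,3R)-2,3-dihydroxybutanedioate]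
Product: 5 diethyl (2R,3R)-2-hydroxy-3-[(4-methoxybenzyl)oxy]butanedioate
Conditions: 4-methoxybenzyl chloride (1.1 equiv), Ag2O (1.5 equiv), CH2Cl2, rt, dark
Reagents that add atoms: 4-methoxybenzyl chloride, COc1ccc(CCl)cc1
Why: Ag2O-promoted Williamson-type mono-etherification of a C2-symmetric diol: either hydroxyl gives the same product, one equivalent of halide limits the bis-ether, and the non-basic conditions should not epimerise the α-hydroxy esters.

Step 3
Reactants: 5 diethyl (2R,3R)-2-hydroxy-3-[(4-methoxybenzyl)oxy]butanedioate
Product: 7 (3R,4S)-4-hydroxy-3-[(4-methoxybenzyl)oxy]oxolan-2-one, via diol ester 6 (not isolated)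
Conditions: BH3·SMe2 (1.05 equiv), NaBH4 (5 mol %), THF, 0 °C to rt; MeOH; then TsOH·H2O (cat.), CH2Cl2, rt
Reagents that add atoms: none
Why: Hydroxyl-directed borane reduction: the free hydroxyl becomes an alkoxyborane that delivers hydride to its own α-ester through a five-membered ring (NaBH4 initiates), so only the ester beside the free hydroxyl should be reduced; acid then closes the primary hydroxyl of 6 onto the remaining ester (γ-lactonisation), which stores the two different chain ends without touching a stereocentre.

Step 4
Reactants: 7 (3R,4S)-4-hydroxy-3-[(4-methoxybenzyl)oxy]oxolan-2-one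
Product: 8 (3R,4S)-4-[(tert-butyldimethylsilyl)oxy]-3-[(4-methoxybenzyl)oxy]oxolan-2-one
Conditions: TBSCl, imidazole, DMF, rt
Reagents that add atoms: tert-butyldimethylsilyl chloride, CC(C)(C)[Si](C)(C)Cl
Why: Standard silylation of a secondary alcohol; this silyl ether will sit on C8 and shield one side of the allene in step 15.

Step 5
Reactants: 8 (3R,4S)-4-[(tert-butyldimethylsilyl)oxy]-3-[(4-methoxybenzyl)oxy]oxolan-2-one
Product: 9 (2R,3S)-3-[(tert-butyldimethylsilyl)oxy]-4-hydroxy-N-methoxy-2-[(4-methoxybenzyl)oxy]-N-methylbutanamide
Conditions: MeNH(OMe)·HCl, Me3Al, CH2Cl2, 0 °C to rt; aqueous potassium sodium tartrate; used at once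
Reagents that add atoms: N,O-dimethylhydroxylamine hydrochloride, Cl.CNOC
Why: Weinreb aminolysis of the lactone gives the C10 acyl group in the form that later stops at the ketone and frees the C7 hydroxyl; 9 is oxidised at once because a γ-hydroxy amide can close back to 8 on standing or with acid.

Step 6
Reactants: 9 (2R,3S)-3-[(tert-butyldimethylsilyl)oxy]-4-hydroxy-N-methoxy-2-[(4-methoxybenzyl)oxy]-N-methylbutanamide
Product: 10 (2R,3R)-3-[(tert-butyldimethylsilyl)oxy]-N-methoxy-2-[(4-methoxybenzyl)oxy]-N-methyl-4-oxobutanamide
Conditions: TEMPO (10 mol %), PhI(OAc)2 (1.2 equiv), CH2Cl2, rt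
Reagents that add atoms: none
Why: Oxoammonium (TEMPO) oxidation of a primary alcohol under almost neutral conditions, chosen so that the α-silyloxy aldehyde is not enolised at C8.

Step 7
Reactants: 10 (2R,3R)-3-[(tert-butyldimethylsilyl)oxy]-N-methoxy-2-[(4-methoxybenzyl)oxy]-N-methyl-4-oxobutanamide
Product: 11 (2R,3S)-3-[(tert-butyldimethylsilyl)oxy]-N-methoxy-2-[(4-methoxybenzyl)oxy]-N-methylpent-4-ynamide
Conditions: dimethyl (1-diazo-2-oxopropyl)phosphonate, K2CO3, MeOH, 0 °C to rt
Reagents that add atoms: dimethyl (1-diazo-2-oxopropyl)phosphonate, CC(=O)C(=[N+]=[N-])P(=O)(OC)OC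
Why: Ohira–Bestmann variant of the Seyferth–Gilbert homologation: the aldehyde becomes the terminal alkyne with one new carbon (C11) under carbonate in methanol at or below room temperature, conditions that usually leave α-alkoxy aldehydes configurationally intact.

Step 8
Reactants: 11 (2R,3S)-3-[(tert-butyldimethylsilyl)oxy]-N-methoxy-2-[(4-methoxybenzyl)oxy]-N-methylpent-4-ynamide
Product: 13 (2R,3S)-3-[(tert-butyldimethylsilyl)oxy]-N-methoxy-2-[(4-methoxybenzyl)oxy]-N-methylhexa-4,5-dienamide, via Mannich base 12 (not isolated)
Conditions: (CH2O)n, CuI (0.5 equiv), dicyclohexylamine (1.8 equiv), 1,4-dioxane, reflux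
Reagents that add atoms: formaldehyde (as paraformaldehyde), C=O
Why: Crabbé homologation: CuI-mediated Mannich coupling of alkyne, formaldehyde and amine gives propargylic amine 12, which loses the imine by an intramolecular 1,5-hydride shift to give the terminal allene (C13 from formaldehyde); the amide, both ethers and C8 are not involved.

Step 9
Reactants: 13 (2R,3S)-3-[(tert-butyldimethylsilyl)oxy]-N-methoxy-2-[(4-methoxybenzyl)oxy]-N-methylhexa-4,5-dienamide
Product: 14 (4R,5S)-5-[(tert-butyldimethylsilyl)oxy]-4-[(4-methoxybenzyl)oxy]-1-(trimethylsilyl)octa-6,7-dien-1-yn-3-one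
Conditions: ethynyltrimethylsilane, n-BuLi, THF, −78 °C; then 13, −78 to −20 °C; aqueous NH4Cl
Reagents that add atoms: ethynyltrimethylsilane, C#C[Si](C)(C)C
Why: Weinreb ketone synthesis: the lithium acetylide adds once, the chelated tetrahedral adduct survives until work-up and the ynone is released only then, so C9 is never exposed to base as a ketone; the allene hydrogens are not acidic enough to react with the acetylide.

Step 10
Reactants: 14 (4R,5S)-5-[(tert-butyldimethylsilyl)oxy]-4-[(4-methoxybenzyl)oxy]-1-(trimethylsilyl)octa-6,7-dien-1-yn-3-one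
Product: 16 (3S,4R,5S)-5-[(tert-butyldimethylsilyl)oxy]-4-[(4-methoxybenzyl)oxy]-3-methylocta-6,7-dien-1-yn-3-ol, via silylated carbinol 15 (not isolated)
Conditions: MeMgBr (3 equiv), THF, −78 °C; then MeOH, K2CO3, rt
Reagents that add atoms: methylmagnesium bromide, C[Mg]Br
Why: Cram-chelate controlled Grignard addition: magnesium bridges the ketone oxygen and the C9 p-methoxybenzyl ether oxygen in a five-membered chelate and methyl enters from the face of H9, away from the C8 chain, which should set C10 with its oxygen anti to the C9 oxygen (the 10R centre of the target); the silylated ynone adds 1,2, and carbonate in methanol then removes the C-silyl group of 15 in the same flask.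

Step 11
Reactants: 16 (3S,4R,5S)-5-[(tert-butyldimethylsilyl)oxy]-4-[(4-methoxybenzyl)oxy]-3-methylocta-6,7-dien-1-yn-3-ol; 3 (2Z)-4-[(tert-butyldimethylsilyl)oxy]-N-methoxy-N,2-dimethylbut-2-enamide
Product: 17 (2Z,7S,8R,9S)-1,9-bis[(tert-butyldimethylsilyl)oxy]-7-hydroxy-8-[(4-methoxybenzyl)oxy]-3,7-dimethyldodeca-2,10,11-trien-5-yn-4-one
Conditions: n-BuLi (2.0 equiv), THF, −78 °C; then 3, −78 to −30 °C; AcOH, −78 °C
Reagents that add atoms: none
Why: Weinreb ketone synthesis with the alkoxide–acetylide dianion of 16: two equivalents of base remove O–H and the acetylenic C–H but not the far less acidic allene hydrogens, the acetylide adds 1,2 to the unsaturated amide, and the cold acidic quench ties up the liberated amine before it can add to the ynone; the Z alkene of 3 is not touched.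

Step 12
Reactants: 17 (2Z,7S,8R,9S)-1,9-bis[(tert-butyldimethylsilyl)oxy]-7-hydroxy-8-[(4-methoxybenzyl)oxy]-3,7-dimethyldodeca-2,10,11-trien-5-yn-4-one
Product: 19 (2R)-5-{(2Z)-4-[(tert-butyldimethylsilyl)oxy]but-2-en-2-yl}-2-{(1R,2S)-2-[(tert-butyldimethylsilyl)oxy]-1-[(4-methoxybenzyl)oxy]penta-3,4-dien-1-yl}-2-methylfuran-3(2H)-one, via enaminone 18 (not isolated)
Conditions: Et2NH (1.5 equiv), EtOH, 0 °C to rt; then AcOH, H2O, THF, rt
Reagents that add atoms: water, O
Why: Classical 3(2H)-furanone synthesis from a γ-hydroxy ynone: the amine adds to C1 (aza-Michael) much faster than to the hindered α-methyl enone and gives enaminone 18, whose carbonyl is a vinylogous amide and no longer activates C5; mild acid then closes O10 onto C3 with loss of water and hydrolyses the C1 iminium to the ketone. An amine is used and not a cationic gold catalyst such as Ph3PAuNTf2, because the allene and the free hydroxyl would react with the latter.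

Step 13
Reactants: 19 (2R)-5-{(2Z)-4-[(tert-butyldimethylsilyl)oxy]but-2-en-2-yl}-2-{(1R,2S)-2-[(tert-butyldimethylsilyl)oxy]-1-[(4-methoxybenzyl)oxy]penta-3,4-dien-1-yl}-2-methylfuran-3(2H)-one
Product: 20 (2R)-2-{(1R,2S)-2-[(tert-butyldimethylsilyl)oxy]-1-[(4-methoxybenzyl)oxy]penta-3,4-dien-1-yl}-5-[(2Z)-4-hydroxybut-2-en-2-yl]-2-methylfuran-3(2H)-one
Conditions: HF·pyridine, pyridine, THF, 0 °C
Reagents that add atoms: none
Why: Kinetically selective desilylation: the primary allylic silyl ether should be cleaved by buffered HF·pyridine much faster than the secondary one at C8, which is flanked by two branched carbons.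

Step 14
Reactants: 20 (2R)-2-{(1R,2S)-2-[(tert-butyldimethylsilyl)oxy]-1-[(4-methoxybenzyl)oxy]penta-3,4-dien-1-yl}-5-[(2Z)-4-hydroxybut-2-en-2-yl]-2-methylfuran-3(2H)-one
Product: 21 (2Z)-3-[(5R)-5-{(1R,2S)-2-[(tert-butyldimethylsilyl)oxy]-1-[(4-methoxybenzyl)oxy]penta-3,4-dien-1-yl}-5-methyl-4-oxo-4,5-dihydrofuran-2-yl]but-2-enal
Conditions: MnO2 (activated, excess), CH2Cl2, rt, dark; filtered and used at once
Reagents that add atoms: none
Why: MnO2 oxidation of an allylic alcohol on a neutral surface, which normally keeps Z geometry; the enal is filtered, concentrated cold and used without chromatography to limit Z to E isomerisation.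

Step 15
Reactants: 21 (2Z)-3-[(5R)-5-{(1R,2S)-2-[(tert-butyldimethylsilyl)oxy]-1-[(4-methoxybenzyl)oxy]penta-3,4-dien-1-yl}-5-methyl-4-oxo-4,5-dihydrofuran-2-yl]but-2-enal; 22 carbon monoxide
Product: 23 (6S,7S,8S,9R,10R)-8-[(tert-butyldimethylsilyl)oxy]-9-[(4-methoxybenzyl)oxy]-1-oxo-3,10-epoxygermacra-2,4Z,11(13)-trien-12,6-olide
Conditions: Ru3(CO)12 (10 mol %), CO (20 atm), 1,4-dioxane, 0.002 M (slow addition of 21), 110 °C
Reagents that add atoms: none
Why: Proposed new method: a zerovalent ruthenium carbonyl fragment binds the C6 aldehyde and the internal C7=C11 bond of the allene and couples them oxidatively to an oxaruthenacyclopentane (C6–C7 formed, ruthenium on O6 and C11); 22 then inserts into the Ru–C11 bond and reductive elimination closes C12–O6. The closest known reaction type is the Ru3(CO)12-catalysed hetero-Pauson–Khand cyclocarbonylation of tethered allenyl aldehydes, which gives cis-fused α-methylene-γ-butyrolactones on five- and six-membered rings; a medium ring and a conjugated aldehyde have not been shown. Ring B closes as a (2+2+1) annulation of C6=O, C7=C11 and 22; the ten-membered carbocycle (nine-membered when counted through the furanone oxygen) closes end-to-end through the same C6–C7 bond, helped by the flat furanone and the Z C4=C5 bond, which hold C6 near C7, and by high dilution. C6 and C7 are set together: both π bonds must lie on one ruthenium with the short tether bridging them from one side, which places C5 and C8 cis on the metallacycle and H6/H7 cis in the lactone; unlike in the small-ring cases this is a preference, not a geometric necessity. Their sense relative to C8 should follow from a staggered C7–C8 arrangement in which the bulky C8 silyloxy group points out of the forming ring and lies anti to the C11–Ru bond, the 7S,8S relation. The step needs the internal and not the terminal allene bond to react (the terminal bond would give a ring larger by two atoms), the aldehyde and not the C1 furanone carbonyl to couple (C1=O is a hindered vinylogous ester that binds side-on poorly, though it would close an easy five-membered ring), and the enal to keep its Z geometry until it cyclises.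

Step 16
Reactants: 23 (6S,7S,8S,9R,10R)-8-[(tert-butyldimethylsilyl)oxy]-9-[(4-methoxybenzyl)oxy]-1-oxo-3,10-epoxygermacra-2,4Z,11(13)-trien-12,6-olide
Product: 24 (6S,7R,8S,9R,10R)-8-hydroxy-9-[(4-methoxybenzyl)oxy]-1-oxo-3,10-epoxygermacra-2,4Z,11(13)-trien-12,6-olide
Conditions: HF·pyridine, THF, 0 °C to rt
Reagents that add atoms: none
Why: Fluoride-mediated desilylation under weakly acidic, non-nucleophilic conditions that the methylene lactone, the dienone and the benzyl-type ether should tolerate (the descriptor at C7 changes with the substituent ranking only).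

Step 17
Reactants: 24 (6S,7R,8S,9R,10R)-8-hydroxy-9-[(4-methoxybenzyl)oxy]-1-oxo-3,10-epoxygermacra-2,4Z,11(13)-trien-12,6-olide
Product: 25 (6S,7S,8S,9R,10R)-9-[(4-methoxybenzyl)oxy]-8-(methacryloyloxy)-1-oxo-3,10-epoxygermacra-2,4Z,11(13)-trien-12,6-olide
Conditions: methacrylic anhydride, Et3N, DMAP (cat.), CH2Cl2, 0 °C
Reagents that add atoms: methacrylic anhydride, CC(=C)C(=O)OC(=O)C(C)=C
Why: Nucleophile-catalysed acylation of a secondary alcohol (DMAP, anhydride); only O8 is free, and low temperature with a short reaction time is chosen to outrun attack of the C8 alkoxide on the lactone carbonyl.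

Step 18
Reactants: 25 (6S,7S,8S,9R,10R)-9-[(4-methoxybenzyl)oxy]-8-(methacryloyloxy)-1-oxo-3,10-epoxygermacra-2,4Z,11(13)-trien-12,6-olide
Product: 26 (6S,7S,8S,9R,10R)-9-hydroxy-8-(methacryloyloxy)-1-oxo-3,10-epoxygermacra-2,4Z,11(13)-trien-12,6-olide (target)
Conditions: DDQ, CH2Cl2–pH 7 phosphate buffer, 0 °C to rt
Reagents that add atoms: none
Why: Oxidative cleavage of the p-methoxybenzyl ether by DDQ through hydride abstraction and hydrolysis of the oxocarbenium ion; the neutral buffered conditions should not touch the three Michael acceptors or the ester.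

## Compound list

1 | 3-methylfuran-2(5H)-one | CC1=CCOC1=O | starting material
2 | (2Z)-4-hydroxy-N-methoxy-N,2-dimethylbut-2-enamide | CON(C)C(=O)/C(C)=C\CO | intermediate
3 | (2Z)-4-[(tert-butyldimethylsilyl)oxy]-N-methoxy-N,2-dimethylbut-2-enamide | CON(C)C(=O)/C(C)=C\CO[Si](C)(C)C(C)(C)C | intermediate
4 | diethyl L-tartrate, diethyl (2R,3R)-2,3-dihydroxybutanedioate | CCOC(=O)[C@H](O)[C@@H](O)C(=O)OCC | starting material
5 | diethyl (2R,3R)-2-hydroxy-3-[(4-methoxybenzyl)oxy]butanedioate | CCOC(=O)[C@H](O)[C@@H](OCc1ccc(OC)cc1)C(=O)OCC | intermediate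
6 | ethyl (2R,3S)-3,4-dihydroxy-2-[(4-methoxybenzyl)oxy]butanoate | OC[C@H](O)[C@@H](OCc1ccc(OC)cc1)C(=O)OCC | intermediate
7 | (3R,4S)-4-hydroxy-3-[(4-methoxybenzyl)oxy]oxolan-2-one | O1C[C@H](O)[C@@H](OCc2ccc(OC)cc2)C1=O | intermediate
8 | (3R,4S)-4-[(tert-butyldimethylsilyl)oxy]-3-[(4-methoxybenzyl)oxy]oxolan-2-one | O1C[C@H](O[Si](C)(C)C(C)(C)C)[C@@H](OCc2ccc(OC)cc2)C1=O | intermediate
9 | (2R,3S)-3-[(tert-butyldimethylsilyl)oxy]-4-hydroxy-N-methoxy-2-[(4-methoxybenzyl)oxy]-N-methylbutanamide | OC[C@H](O[Si](C)(C)C(C)(C)C)[C@@H](OCc1ccc(OC)cc1)C(=O)N(C)OC | intermediate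
10 | (2R,3R)-3-[(tert-butyldimethylsilyl)oxy]-N-methoxy-2-[(4-methoxybenzyl)oxy]-N-methyl-4-oxobutanamide | O=C[C@H](O[Si](C)(C)C(C)(C)C)[C@@H](OCc1ccc(OC)cc1)C(=O)N(C)OC | intermediate
11 | (2R,3S)-3-[(tert-butyldimethylsilyl)oxy]-N-methoxy-2-[(4-methoxybenzyl)oxy]-N-methylpent-4-ynamide | C#C[C@H](O[Si](C)(C)C(C)(C)C)[C@@H](OCc1ccc(OC)cc1)C(=O)N(C)OC | intermediate
12 | (2R,3S)-3-[(tert-butyldimethylsilyl)oxy]-6-(dicyclohexylamino)-N-methoxy-2-[(4-methoxybenzyl)oxy]-N-methylhex-4-ynamide | C1CCCCC1N(C1CCCCC1)CC#C[C@H](O[Si](C)(C)C(C)(C)C)[C@@H](OCc1ccc(OC)cc1)C(=O)N(C)OC | intermediate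
13 | (2R,3S)-3-[(tert-butyldimethylsilyl)oxy]-N-methoxy-2-[(4-methoxybenzyl)oxy]-N-methylhexa-4,5-dienamide | C=C=C[C@H](O[Si](C)(C)C(C)(C)C)[C@@H](OCc1ccc(OC)cc1)C(=O)N(C)OC | intermediate
14 | (4R,5S)-5-[(tert-butyldimethylsilyl)oxy]-4-[(4-methoxybenzyl)oxy]-1-(trimethylsilyl)octa-6,7-dien-1-yn-3-one | C=C=C[C@H](O[Si](C)(C)C(C)(C)C)[C@@H](OCc1ccc(OC)cc1)C(=O)C#C[Si](C)(C)C | intermediate
15 | (3S,4R,5S)-5-[(tert-butyldimethylsilyl)oxy]-4-[(4-methoxybenzyl)oxy]-3-methyl-1-(trimethylsilyl)octa-6,7-dien-1-yn-3-ol | C=C=C[C@H](O[Si](C)(C)C(C)(C)C)[C@@H](OCc1ccc(OC)cc1)[C@@](C)(O)C#C[Si](C)(C)C | intermediate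
16 | (3S,4R,5S)-5-[(tert-butyldimethylsilyl)oxy]-4-[(4-methoxybenzyl)oxy]-3-methylocta-6,7-dien-1-yn-3-ol | C=C=C[C@H](O[Si](C)(C)C(C)(C)C)[C@@H](OCc1ccc(OC)cc1)[C@@](C)(O)C#C | intermediate
17 | (2Z,7S,8R,9S)-1,9-bis[(tert-butyldimethylsilyl)oxy]-7-hydroxy-8-[(4-methoxybenzyl)oxy]-3,7-dimethyldodeca-2,10,11-trien-5-yn-4-one | C=C=C[C@H](O[Si](C)(C)C(C)(C)C)[C@@H](OCc1ccc(OC)cc1)[C@@](C)(O)C#CC(=O)/C(C)=C\CO[Si](C)(C)C(C)(C)C | intermediate
18 | (2Z,5E,7S,8R,9S)-1,9-bis[(tert-butyldimethylsilyl)oxy]-6-(diethylamino)-7-hydroxy-8-[(4-methoxybenzyl)oxy]-3,7-dimethyldodeca-2,5,10,11-tetraen-4-one (enamine geometry drawn as E, immaterial) | C=C=C[C@H](O[Si](C)(C)C(C)(C)C)[C@@H](OCc1ccc(OC)cc1)[C@@](C)(O)/C(N(CC)CC)=C\C(=O)/C(C)=C\CO[Si](C)(C)C(C)(C)C | intermediate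
19 | (2R)-5-{(2Z)-4-[(tert-butyldimethylsilyl)oxy]but-2-en-2-yl}-2-{(1R,2S)-2-[(tert-butyldimethylsilyl)oxy]-1-[(4-methoxybenzyl)oxy]penta-3,4-dien-1-yl}-2-methylfuran-3(2H)-one | CC(C)(C)[Si](C)(C)OC/C=C(/C)C1=CC(=O)[C@](C)(O1)[C@H](OCc2ccc(OC)cc2)[C@@H](O[Si](C)(C)C(C)(C)C)C=C=C | intermediate
20 | (2R)-2-{(1R,2S)-2-[(tert-butyldimethylsilyl)oxy]-1-[(4-methoxybenzyl)oxy]penta-3,4-dien-1-yl}-5-[(2Z)-4-hydroxybut-2-en-2-yl]-2-methylfuran-3(2H)-one | OC/C=C(/C)C1=CC(=O)[C@](C)(O1)[C@H](OCc2ccc(OC)cc2)[C@@H](O[Si](C)(C)C(C)(C)C)C=C=C | intermediate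
21 | (2Z)-3-[(5R)-5-{(1R,2S)-2-[(tert-butyldimethylsilyl)oxy]-1-[(4-methoxybenzyl)oxy]penta-3,4-dien-1-yl}-5-methyl-4-oxo-4,5-dihydrofuran-2-yl]but-2-enal | O=C/C=C(/C)C1=CC(=O)[C@](C)(O1)[C@H](OCc2ccc(OC)cc2)[C@@H](O[Si](C)(C)C(C)(C)C)C=C=C | intermediate
22 | carbon monoxide | [C-]#[O+] | starting material
23 | (6S,7S,8S,9R,10R)-8-[(tert-butyldimethylsilyl)oxy]-9-[(4-methoxybenzyl)oxy]-1-oxo-3,10-epoxygermacra-2,4Z,11(13)-trien-12,6-olide | CC(C)(C)[Si](C)(C)O[C@H]1[C@H]2C(=C)C(=O)O[C@H]2/C=C(/C)C2=CC(=O)[C@](C)(O2)[C@@H]1OCc1ccc(OC)cc1 | intermediate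
24 | (6S,7R,8S,9R,10R)-8-hydroxy-9-[(4-methoxybenzyl)oxy]-1-oxo-3,10-epoxygermacra-2,4Z,11(13)-trien-12,6-olide | O[C@H]1[C@H]2C(=C)C(=O)O[C@H]2/C=C(/C)C2=CC(=O)[C@](C)(O2)[C@@H]1OCc1ccc(OC)cc1 | intermediate
25 | (6S,7S,8S,9R,10R)-9-[(4-methoxybenzyl)oxy]-8-(methacryloyloxy)-1-oxo-3,10-epoxygermacra-2,4Z,11(13)-trien-12,6-olide | C=C(C)C(=O)O[C@H]1[C@H]2C(=C)C(=O)O[C@H]2/C=C(/C)C2=CC(=O)[C@](C)(O2)[C@@H]1OCc1ccc(OC)cc1 | intermediate
26 | (6S,7S,8S,9R,10R)-9-hydroxy-8-(methacryloyloxy)-1-oxo-3,10-epoxygermacra-2,4Z,11(13)-trien-12,6-olide | C=C(C)C(=O)O[C@H]1[C@H]2C(=C)C(=O)O[C@H]2/C=C(/C)C2=CC(=O)[C@](C)(O2)[C@@H]1O | target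

## Step count and least certain steps

Total step count: 18. Longest linear sequence: 17 steps (steps 2 to 18, from 4); step 1 is the one-step side branch.

**Step 15 (key step).** Most likely failures:
- coupling at the wrong carbonyl: the C1 furanone ketone is three atoms from the allene and would close an easy five-membered ring, whereas the aldehyde must close a strained medium ring;
- oligomerisation in place of ring closure;
- isomerisation of the Z enal to E before it cyclises, after which C6 cannot reach C7;
- reaction at the terminal allene bond;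
- poor facial selectivity (trans fusion, or the wrong sense towards C8), because the cis preference is not enforced geometrically at this ring size.

Fallback, from 21 back to 23, using known reaction types in separate steps. Platinum-catalysed diboration of the terminal allene bond (B2pin2, Pt(dba)2, PCy3, toluene, 50 °C) should give the (Z)-2-boryl allylboronate F1, which is not isolated. Its allylboron end adds to the C6 aldehyde through a six-membered cyclic transition state (intramolecular allylboration, C7 attacking C6), and hydrolytic work-up gives the ring-closed homoallylic alcohol carrying a C11 alkenylboronate F2. A Z γ-substituted allylboronate gives the syn adduct, which corresponds to the cis lactone. Iododeboronation (NaOMe, then I2, THF–MeOH, −78 °C) gives the alkenyl iodide F3, and carbonylative lactonisation (Pd(PPh3)4, CO 1 atm, Et3N, MeCN, 50 °C) closes ring B to 23.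

**Step 12.** Most likely failure: reversible addition of the amine at C5 of the cross-conjugated enone, with relaxation of C4=C5 from Z to the more stable E, or stalling at the enaminone.

Fallback, from 16 back to 19, in which no amine meets the Z enone. Double deprotonation of 16 (n-BuLi, 2 equiv, THF, −78 °C) and methyl chloroformate give the γ-hydroxy ynoate F4. NaOMe in methanol adds methoxide to the triple bond and the ester lactonises onto the tertiary hydroxyl, giving the 4-methoxyfuran-2(5H)-one F5. Separately, commercial but-2-yn-1-ol is hydroaluminated with NaAlH2(OCH2CH2OMe)2 and iodinated to (2Z)-3-iodobut-2-en-1-ol F6, which is silylated (TBSCl, imidazole) to the silyl ether F7. Iodine–lithium exchange on F7 (t-BuLi, Et2O, −78 °C) and addition of the alkenyllithium to the lactone carbonyl of F5, followed by dilute acid, give 19 with loss of methanol.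

**Step 1.** Most likely failure: re-lactonisation of the Z hydroxy amide with loss of the amine before silylation, or conjugate addition of the aluminium amide to the butenolide.

Fallback, from 1 back to 3. LiOH in aqueous THF opens the lactone to lithium (2Z)-4-hydroxy-2-methylbut-2-enoate F8, which keeps its geometry while it stays a salt. TBSCl and imidazole in DMF silylate both oxygens to the silyl ester silyl ether F9. K2CO3 in aqueous methanol cleaves only the silyl ester, giving (2Z)-4-[(tert-butyldimethylsilyl)oxy]-2-methylbut-2-enoic acid F10. Carbodiimide coupling with N,O-dimethylhydroxylamine hydrochloride and N-methylmorpholine gives 3.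

**Step 17.** Most likely failure: translactonisation, the freed C8 hydroxyl attacking C12 under the basic acylation conditions so that the lactone migrates from O6 to O8; slow acylation of the hindered alcohol makes this worse.

Fallback, from 19 back to 25, placing the ester before the lactone exists. Both silyl ethers of 19 are removed (HF·pyridine, excess, THF, rt) to the diol F11. TEMPO with PhI(OAc)2 oxidises only the primary allylic alcohol to the hydroxy enal F12. Methacrylic anhydride with DMAP esterifies the C8 hydroxyl to the methacrylate enal F13. Cyclocarbonylation under the conditions of step 15 then gives 25 directly, and step 18 completes the route.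

## Further compounds

F1 | step 15 | bis(pinacolboronate) of 21: the allene replaced by (Z)-C7H=C11(Bpin)–C13H2(Bpin), all else as in 21 | O=C/C=C(/C)C1=CC(=O)[C@](C)(O1)[C@H](OCc2ccc(OC)cc2)[C@@H](O[Si](C)(C)C(C)(C)C)/C=C(/B2OC(C)(C)C(C)(C)O2)CB2OC(C)(C)C(C)(C)O2
F2 | step 15 | ring-closed alcohol: 23 with ring B replaced by a free (6S)-hydroxyl and, on C7, a 1-(4,4,5,5-tetramethyl-1,3,2-dioxaborolan-2-yl)vinyl group | CC(C)(C)[Si](C)(C)O[C@H]1[C@@H](C(=C)B2OC(C)(C)C(C)(C)O2)[C@@H](O)/C=C(/C)C2=CC(=O)[C@](C)(O2)[C@@H]1OCc1ccc(OC)cc1
F3 | step 15 | as F2 with a 1-iodovinyl group on C7 | CC(C)(C)[Si](C)(C)O[C@H]1[C@@H](C(I)=C)[C@@H](O)/C=C(/C)C2=CC(=O)[C@](C)(O2)[C@@H]1OCc1ccc(OC)cc1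
F4 | step 12 | methyl (4S,5R,6S)-6-[(tert-butyldimethylsilyl)oxy]-4-hydroxy-5-[(4-methoxybenzyl)oxy]-4-methylnona-7,8-dien-2-ynoate | C=C=C[C@H](O[Si](C)(C)C(C)(C)C)[C@@H](OCc1ccc(OC)cc1)[C@@](C)(O)C#CC(=O)OC
F5 | step 12 | (5R)-5-{(1R,2S)-2-[(tert-butyldimethylsilyl)oxy]-1-[(4-methoxybenzyl)oxy]penta-3,4-dien-1-yl}-4-methoxy-5-methylfuran-2(5H)-one | C=C=C[C@H](O[Si](C)(C)C(C)(C)C)[C@@H](OCc1ccc(OC)cc1)[C@@]1(C)OC(=O)C=C1OC
F6 | step 12 | (2Z)-3-iodobut-2-en-1-ol | C/C(I)=C/CO
F7 | step 12 | tert-butyl{[(2Z)-3-iodobut-2-en-1-yl]oxy}dimethylsilane | C/C(I)=C/CO[Si](C)(C)C(C)(C)C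
F8 | step 1 | lithium (2Z)-4-hydroxy-2-methylbut-2-enoate | [Li+].[O-]C(=O)/C(C)=C\CO
F9 | step 1 | tert-butyldimethylsilyl (2Z)-4-[(tert-butyldimethylsilyl)oxy]-2-methylbut-2-enoate | CC(C)(C)[Si](C)(C)OC(=O)/C(C)=C\CO[Si](C)(C)C(C)(C)C
F10 | step 1 | (2Z)-4-[(tert-butyldimethylsilyl)oxy]-2-methylbut-2-enoic acid | OC(=O)/C(C)=C\CO[Si](C)(C)C(C)(C)C
F11 | step 17 | (2R)-5-[(2Z)-4-hydroxybut-2-en-2-yl]-2-{(1R,2S)-2-hydroxy-1-[(4-methoxybenzyl)oxy]penta-3,4-dien-1-yl}-2-methylfuran-3(2H)-one | OC/C=C(/C)C1=CC(=O)[C@](C)(O1)[C@H](OCc2ccc(OC)cc2)[C@@H](O)C=C=C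
F12 | step 17 | (2Z)-3-[(5R)-5-{(1R,2S)-2-hydroxy-1-[(4-methoxybenzyl)oxy]penta-3,4-dien-1-yl}-5-methyl-4-oxo-4,5-dihydrofuran-2-yl]but-2-enal | O=C/C=C(/C)C1=CC(=O)[C@](C)(O1)[C@H](OCc2ccc(OC)cc2)[C@@H](O)C=C=C
F13 | step 17 | (1R,2S)-1-[(4-methoxybenzyl)oxy]-1-{(2R)-2-methyl-3-oxo-5-[(2Z)-4-oxobut-2-en-2-yl]-2,3-dihydrofuran-2-yl}penta-3,4-dien-2-yl 2-methylprop-2-enoate | O=C/C=C(/C)C1=CC(=O)[C@](C)(O1)[C@H](OCc2ccc(OC)cc2)[C@@H](OC(=O)C(C)=C)C=C=C
A1 | alternative 1 | ten-membered C6 ketone with Z C4=C5, C3 dimethyl ketal, C1≡C2 alkyne, C9/C10 acetonide, C8 p-methoxybenzyl ether and a C7 CH2CO2Me arm | O=C1/C=C(/C)C(OC)(OC)C#C[C@]2(C)OC(C)(C)O[C@@H]2[C@@H](OCc2ccc(OC)cc2)[C@H]1CC(=O)OC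
A2 | alternative 1 | guaiacol (2-methoxyphenol) | COc1ccccc1O
A3 | alternative 2 | ten-membered C9 ketone with free C8 hydroxyl, ring A in place, C6 silyl ether and a C7 3-(silyloxy)prop-1-en-2-yl branch | O=C1[C@@H](O)[C@@H](C(=C)CO[Si](C)(C)C(C)(C)C)[C@@H](O[Si](C)(C)C(C)(C)C)/C=C(/C)C2=CC(=O)[C@]1(C)O2
A4 | alternative 3 | ten-membered C1 ketone / C10 tertiary alcohol with C3 dithiane, C9 silyl ether, C8 p-methoxybenzyl ether, C6 triethylsilyl ether and a C7 3-(triethylsilyloxy)prop-1-en-2-yl branch | COc1ccc(CO[C@H]2[C@@H](C(=C)CO[Si](CC)(CC)CC)[C@@H](O[Si](CC)(CC)CC)/C=C(/C)C3(SCCCS3)CC(=O)[C@](C)(O)[C@@H]2O[Si](C)(C)C(C)(C)C)cc1
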